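## Retrosynthetic overview

1. Target 23 ⇐ global desilylation of deca-silyl ether 22 ⇐ Heck coupling of tris(dihydrobenzofuran) bromide 18 with catechol styrene 21.
2. Each trans-2,3-diaryl-2,3-dihydrobenzofuran is cut at O1–C2: a catalytic enantioselective dehydrative hydroalkoxylation (C–O ring closure) of an o-hydroxyaryl tertiary benzylic alcohol, which passes through a triarylethylene.
3. Each tertiary alcohol ⇐ aryllithium (from the C4 bromide of the previously made ring) + one common bromo-deoxybenzoin, used as its sodium phenoxide 5, which is made once from 5-bromoresorcinol and 4-hydroxyphenylacetic acid and isolated.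
4. Ring order: ring C (2R,3R) → ring B (2S,3S, mirror-image catalyst) → ring A (2R,3R). The C4 bromine of each new ring is the handle for the next cycle and finally for the stilbene.

## Assumptions and abbreviations

- TBS = tert-butyldimethylsilyl; TBSO = tert-butyldimethylsilyloxy.
- IDPi-A = one enantiomer of a confined BINOL-derived imidodiphosphorimidate Brønsted acid (two 3,3'-bis[3,5-bis(trifluoromethyl)phenyl]-BINOL phosphorus units joined through N–H, each phosphorus carrying an N-triflyl imino group). IDPi-A is defined as the enantiomer that closes the ring as (2R,3R), and ent-IDPi-A is its mirror image. Which BINOL configuration this is cannot be predicted and is fixed by the first experiment.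
- "unit C" = (2R,3R)-3-[3,5-bis(TBSO)phenyl]-6-(TBSO)-2-[4-(TBSO)phenyl]-2,3-dihydro-1-benzofuran-4-yl.
- "unit BC" = (2S,3S)-6-(TBSO)-2-[4-(TBSO)phenyl]-3-(unit C)-2,3-dihydro-1-benzofuran-4-yl.
- 5-Bromoresorcinol is taken as a commercial starting material.

## Route

Step 1
Reactants: 1 5-bromobenzene-1,3-diol; 2 2-(4-hydroxyphenyl)acetic acid
Product: 3 1-(2-bromo-4,6-dihydroxyphenyl)-2-(4-hydroxyphenyl)ethan-1-one
Conditions: BF3·OEt2 (solvent), 85 °C, 3 h; then aq. NaOAc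
Reagents that add atoms: none
Why: Friedel–Crafts C-acylation of a resorcinol by an arylacetic acid in BF3·OEt2 (the standard deoxybenzoin synthesis) goes ortho to one OH and para to the other, which in a 5-substituted resorcinol is the carbon next to the substituent, and the chelated o-hydroxy ketone is not acylated again.

Step 2
Reactants: 3 1-(2-bromo-4,6-dihydroxyphenyl)-2-(4-hydroxyphenyl)ethan-1-one
Product: 4 1-[2-bromo-6-hydroxy-4-(TBSO)phenyl]-2-[4-(TBSO)phenyl]ethan-1-one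
Conditions: TBSCl (2.1 equiv), imidazole, DMF, 0 °C
Reagents that add atoms: tert-butyldimethylsilyl chloride (TBSCl), CC(C)(C)[Si](C)(C)Cl
Why: Chemoselective silyl ether formation on the two free phenols, the 6-OH being hydrogen-bonded to the ketone and left untouched.

Step 3
Reactants: 4 1-[2-bromo-6-hydroxy-4-(TBSO)phenyl]-2-[4-(TBSO)phenyl]ethan-1-one
Product: 5 sodium 3-bromo-5-(TBSO)-2-{2-[4-(TBSO)phenyl]acetyl}phenolate
Conditions: NaH (1.0 equiv), THF, 0 °C → rt, 30 min; evaporated, solid kept under argon at −20 °C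
Reagents that add atoms: sodium hydride, [Na+].[H-]
Why: Irreversible acid–base deprotonation (phenoxide formation) of the phenol, which is far more acidic than the benzylic ketone CH2, gives a chelated sodium 2-acylphenoxide that is a weak nucleophile and isolable; it is made once as the common electrophile for steps 5, 7 and 9, so that no aryllithium is spent on the phenol.

Step 4
Reactants: 1 5-bromobenzene-1,3-diol
Product: 6 1-bromo-3,5-bis(TBSO)benzene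
Conditions: TBSCl (2.3 equiv), imidazole, DMF, rt
Reagents that add atoms: tert-butyldimethylsilyl chloride (TBSCl), CC(C)(C)[Si](C)(C)Cl
Why: Standard phenol silylation (silyl ether formation).

Step 5
Reactants: 6 1-bromo-3,5-bis(TBSO)benzene; 5 sodium 3-bromo-5-(TBSO)-2-{2-[4-(TBSO)phenyl]acetyl}phenolate
Product: 8 rac-1-[2-bromo-6-hydroxy-4-(TBSO)phenyl]-1-[3,5-bis(TBSO)phenyl]-2-[4-(TBSO)phenyl]ethan-1-ol, via aryllithium 7 (not isolated)
Conditions: 6, n-BuLi (1.0 equiv), THF, −78 °C; cannulated into 5 and LaCl3·2LiCl (1.0 equiv) in THF, −78 → 0 °C; aq. NH4Cl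
Reagents that add atoms: none
Why: Bromine–lithium exchange and 1,2-addition of the aryllithium to the ketone (the carbonyl-addition route to triarylethylene precursors), with the Lewis acid LaCl3·2LiCl activating the carbonyl and suppressing enolisation without being consumed; the carbinol centre is racemic and is erased in step 6.

Step 6
Reactants: 8 rac-1-[2-bromo-6-hydroxy-4-(TBSO)phenyl]-1-[3,5-bis(TBSO)phenyl]-2-[4-(TBSO)phenyl]ethan-1-ol
Product: 10 (2R,3R)-4-bromo-3-[3,5-bis(TBSO)phenyl]-6-(TBSO)-2-[4-(TBSO)phenyl]-2,3-dihydro-1-benzofuran, via triarylethylene 9 (not isolated)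
Conditions: IDPi-A (5 mol %), 5 Å molecular sieves, toluene (0.02 M), 40 °C
Reagents that add atoms: none
Why: Proposed new method: the confined chiral acid ionises the tertiary o-hydroxybenzylic alcohol to a diaryl o-quinone methide that tautomerises to triarylethylene 9; enantio-determining proton transfer to the diaryl carbon inside the chiral anion pocket gives a 4-silyloxybenzyl cation paired with the chiral anion, and the ortho phenol closes the five-membered ring by C–O bond formation anti to the C3 aryl group (trans, also the thermodynamic isomer), so C3 is set by the catalyst and C2 by the ring closure; the closest known reaction types are imidodiphosphorimidate-catalysed asymmetric intramolecular hydroalkoxylation of alkenes and the acid-mediated quinone-methide ring closures of stilbene oligomers.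

Step 7
Reactants: 10 (2R,3R)-4-bromo-3-[3,5-bis(TBSO)phenyl]-6-(TBSO)-2-[4-(TBSO)phenyl]-2,3-dihydro-1-benzofuran; 5 sodium 3-bromo-5-(TBSO)-2-{2-[4-(TBSO)phenyl]acetyl}phenolate
Product: 12 1-[2-bromo-6-hydroxy-4-(TBSO)phenyl]-2-[4-(TBSO)phenyl]-1-(unit C)ethan-1-ol (both carbinol epimers), via aryllithium 11 (not isolated)
Conditions: 10, n-BuLi (1.0 equiv), THF, −78 °C; cannulated into 5 (1.5 equiv) and LaCl3·2LiCl (1.5 equiv) in THF, −78 → 0 °C; aq. NH4Cl (unreacted 5 returns as 4)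
Reagents that add atoms: none
Why: Same bromine–lithium exchange and carbonyl addition as step 5, now with a hindered aryllithium so that enolisation of 5 is the main competitor; both carbinol epimers are carried on because that centre is erased in step 8, and the ring C stereocentres are untouched.

Step 8
Reactants: 12 1-[2-bromo-6-hydroxy-4-(TBSO)phenyl]-2-[4-(TBSO)phenyl]-1-(unit C)ethan-1-ol
Product: 14 (2S,3S)-4-bromo-6-(TBSO)-2-[4-(TBSO)phenyl]-3-(unit C)-2,3-dihydro-1-benzofuran, via triarylethylene 13 (not isolated)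
Conditions: ent-IDPi-A (5–10 mol %), 5 Å molecular sieves, toluene (0.02 M), 40 °C
Reagents that add atoms: none
Why: Proposed new method: same ionisation, tautomerisation to 13, catalyst-controlled protonation at the diaryl carbon and trans-selective C–O closure as in step 6, with the mirror-image acid because the local sense of ring B is opposite to that of ring C, the catalyst being expected to override the remote ring C stereocentres; the closest known reaction type is again chiral-acid-catalysed asymmetric intramolecular hydroalkoxylation.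

Step 9
Reactants: 14 (2S,3S)-4-bromo-6-(TBSO)-2-[4-(TBSO)phenyl]-3-(unit C)-2,3-dihydro-1-benzofuran; 5 sodium 3-bromo-5-(TBSO)-2-{2-[4-(TBSO)phenyl]acetyl}phenolate
Product: 16 1-[2-bromo-6-hydroxy-4-(TBSO)phenyl]-2-[4-(TBSO)phenyl]-1-(unit BC)ethan-1-ol (both carbinol epimers), via aryllithium 15 (not isolated)
Conditions: 14, n-BuLi (1.0 equiv), THF, −78 °C; cannulated into 5 (1.5 equiv) and LaCl3·2LiCl (1.5 equiv) in THF, −78 → 0 °C; aq. NH4Cl (unreacted 5 returns as 4)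
Reagents that add atoms: none
Why: Third bromine–lithium exchange and 1,2-carbonyl addition, as in step 7; the new carbinol centre is erased in step 10 and the four existing stereocentres are untouched.

Step 10
Reactants: 16 1-[2-bromo-6-hydroxy-4-(TBSO)phenyl]-2-[4-(TBSO)phenyl]-1-(unit BC)ethan-1-ol
Product: 18 (2R,3R)-4-bromo-6-(TBSO)-2-[4-(TBSO)phenyl]-3-(unit BC)-2,3-dihydro-1-benzofuran, via triarylethylene 17 (not isolated)
Conditions: IDPi-A (5–10 mol %), 5 Å molecular sieves, toluene (0.02 M), 40 °C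
Reagents that add atoms: none
Why: Proposed new method: same chiral-acid-catalysed dehydrative hydroalkoxylation through 17 as in step 6 (catalyst-controlled protonation sets C3, anti C–O closure sets C2 trans), using IDPi-A again because ring A has the same local sense as ring C; the closest known reaction type is chiral-acid-catalysed asymmetric intramolecular hydroalkoxylation.

Step 11
Reactants: 19 3,4-dihydroxybenzaldehyde
Product: 20 3,4-bis(TBSO)benzaldehyde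
Conditions: TBSCl (2.3 equiv), imidazole, DMF, rt
Reagents that add atoms: tert-butyldimethylsilyl chloride (TBSCl), CC(C)(C)[Si](C)(C)Cl
Why: Standard phenol silylation (silyl ether formation).

Step 12
Reactants: 20 3,4-bis(TBSO)benzaldehyde
Product: 21 4-ethenyl-1,2-bis(TBSO)benzene
Conditions: Ph3PCH3Br, KOtBu, THF, 0 °C → rt
Reagents that add atoms: methyltriphenylphosphonium bromide, C[P+](c1ccccc1)(c1ccccc1)c1ccccc1.[Br-]
Why: Wittig methylenation of an aromatic aldehyde with the non-stabilised ylide.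

Step 13
Reactants: 18 (2R,3R)-4-bromo-6-(TBSO)-2-[4-(TBSO)phenyl]-3-(unit BC)-2,3-dihydro-1-benzofuran; 21 4-ethenyl-1,2-bis(TBSO)benzene
Product: 22 (2R,3R)-4-{(E)-2-[3,4-bis(TBSO)phenyl]ethenyl}-6-(TBSO)-2-[4-(TBSO)phenyl]-3-(unit BC)-2,3-dihydro-1-benzofuran
Conditions: Pd(OAc)2 (5 mol %), [HP(t-Bu)3]BF4 (10 mol %), Cy2NMe, 1,4-dioxane, 80 °C
Reagents that add atoms: none
Why: Mizoroki–Heck reaction in which the bulky electron-rich phosphine allows oxidative addition into the hindered electron-rich aryl bromide and syn β-hydride elimination gives the E-stilbene; no stereocentre is touched.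

Step 14
Reactants: 22 (2R,3R)-4-{(E)-2-[3,4-bis(TBSO)phenyl]ethenyl}-6-(TBSO)-2-[4-(TBSO)phenyl]-3-(unit BC)-2,3-dihydro-1-benzofuran
Product: 23 (2R,3R)-4-[(E)-2-(3,4-dihydroxyphenyl)ethenyl]-2-(4-hydroxyphenyl)-3-{(2S,3S)-6-hydroxy-2-(4-hydroxyphenyl)-3-[(2R,3R)-3-(3,5-dihydroxyphenyl)-6-hydroxy-2-(4-hydroxyphenyl)-2,3-dihydro-1-benzofuran-4-yl]-2,3-dihydro-1-benzofuran-4-yl}-2,3-dihydro-1-benzofuran-6-ol
Conditions: HF·pyridine, pyridine, THF, 0 °C → rt, argon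
Reagents that add atoms: none
Why: Fluoride-mediated cleavage of all ten aryl silyl ethers under buffered conditions that leave the benzylic ethers of the dihydrobenzofurans, the stilbene and the catechol intact; no stereocentre is touched.

## Compound list

1 | 5-bromobenzene-1,3-diol (5-bromoresorcinol) | Oc1cc(O)cc(Br)c1 | starting material
2 | 2-(4-hydroxyphenyl)acetic acid | OC(=O)Cc1ccc(O)cc1 | starting material
3 | 1-(2-bromo-4,6-dihydroxyphenyl)-2-(4-hydroxyphenyl)ethan-1-one | O=C(Cc1ccc(O)cc1)c1c(O)cc(O)cc1Br | intermediate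
4 | 1-[2-bromo-6-hydroxy-4-(TBSO)phenyl]-2-[4-(TBSO)phenyl]ethan-1-one | O=C(Cc1ccc(O[Si](C)(C)C(C)(C)C)cc1)c1c(O)cc(O[Si](C)(C)C(C)(C)C)cc1Br | intermediate
5 | sodium 3-bromo-5-(TBSO)-2-{2-[4-(TBSO)phenyl]acetyl}phenolate (sodium phenoxide of 4) | [Na+].[O-]c1cc(O[Si](C)(C)C(C)(C)C)cc(Br)c1C(=O)Cc1ccc(O[Si](C)(C)C(C)(C)C)cc1 | intermediate
6 | 1-bromo-3,5-bis(TBSO)benzene | Brc1cc(O[Si](C)(C)C(C)(C)C)cc(O[Si](C)(C)C(C)(C)C)c1 | intermediate
7 | [3,5-bis(TBSO)phenyl]lithium (not isolated) | [Li]c1cc(O[Si](C)(C)C(C)(C)C)cc(O[Si](C)(C)C(C)(C)C)c1 | intermediate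
8 | rac-1-[2-bromo-6-hydroxy-4-(TBSO)phenyl]-1-[3,5-bis(TBSO)phenyl]-2-[4-(TBSO)phenyl]ethan-1-ol | OC(Cc1ccc(O[Si](C)(C)C(C)(C)C)cc1)(c1cc(O[Si](C)(C)C(C)(C)C)cc(O[Si](C)(C)C(C)(C)C)c1)c1c(O)cc(O[Si](C)(C)C(C)(C)C)cc1Br | intermediate
9 | 3-bromo-2-{1-[3,5-bis(TBSO)phenyl]-2-[4-(TBSO)phenyl]ethenyl}-5-(TBSO)phenol, E/Z mixture (not isolated) | Oc1cc(O[Si](C)(C)C(C)(C)C)cc(Br)c1C(=Cc1ccc(O[Si](C)(C)C(C)(C)C)cc1)c1cc(O[Si](C)(C)C(C)(C)C)cc(O[Si](C)(C)C(C)(C)C)c1 | intermediate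
10 | (2R,3R)-4-bromo-3-[3,5-bis(TBSO)phenyl]-6-(TBSO)-2-[4-(TBSO)phenyl]-2,3-dihydro-1-benzofuran (unit C bromide) | Brc1cc(O[Si](C)(C)C(C)(C)C)cc2c1[C@@H](c1cc(O[Si](C)(C)C(C)(C)C)cc(O[Si](C)(C)C(C)(C)C)c1)[C@H](c1ccc(O[Si](C)(C)C(C)(C)C)cc1)O2 | intermediate
11 | 4-lithio analogue of 10 (not isolated) | [Li]c1cc(O[Si](C)(C)C(C)(C)C)cc2c1[C@@H](c1cc(O[Si](C)(C)C(C)(C)C)cc(O[Si](C)(C)C(C)(C)C)c1)[C@H](c1ccc(O[Si](C)(C)C(C)(C)C)cc1)O2 | intermediate
12 | 1-[2-bromo-6-hydroxy-4-(TBSO)phenyl]-2-[4-(TBSO)phenyl]-1-(unit C)ethan-1-ol, both carbinol epimers | OC(Cc1ccc(O[Si](C)(C)C(C)(C)C)cc1)(c1c(O)cc(O[Si](C)(C)C(C)(C)C)cc1Br)c1cc(O[Si](C)(C)C(C)(C)C)cc2c1[C@@H](c1cc(O[Si](C)(C)C(C)(C)C)cc(O[Si](C)(C)C(C)(C)C)c1)[C@H](c1ccc(O[Si](C)(C)C(C)(C)C)cc1)O2 | intermediate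
13 | 3-bromo-5-(TBSO)-2-{2-[4-(TBSO)phenyl]-1-(unit C)ethenyl}phenol, E/Z mixture (not isolated) | Oc1cc(O[Si](C)(C)C(C)(C)C)cc(Br)c1C(=Cc1ccc(O[Si](C)(C)C(C)(C)C)cc1)c1cc(O[Si](C)(C)C(C)(C)C)cc2c1[C@@H](c1cc(O[Si](C)(C)C(C)(C)C)cc(O[Si](C)(C)C(C)(C)C)c1)[C@H](c1ccc(O[Si](C)(C)C(C)(C)C)cc1)O2 | intermediate
14 | (2S,3S)-4-bromo-6-(TBSO)-2-[4-(TBSO)phenyl]-3-(unit C)-2,3-dihydro-1-benzofuran (unit BC bromide) | CC(C)(C)[Si](C)(C)Oc1ccc([C@H]2Oc3cc(O[Si](C)(C)C(C)(C)C)cc(Br)c3[C@@H]2c2cc(O[Si](C)(C)C(C)(C)C)cc3c2[C@@H](c2cc(O[Si](C)(C)C(C)(C)C)cc(O[Si](C)(C)C(C)(C)C)c2)[C@H](c2ccc(O[Si](C)(C)C(C)(C)C)cc2)O3)cc1 | intermediate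
15 | 4-lithio analogue of 14 (not isolated) | CC(C)(C)[Si](C)(C)Oc1ccc([C@H]2Oc3cc(O[Si](C)(C)C(C)(C)C)cc([Li])c3[C@@H]2c2cc(O[Si](C)(C)C(C)(C)C)cc3c2[C@@H](c2cc(O[Si](C)(C)C(C)(C)C)cc(O[Si](C)(C)C(C)(C)C)c2)[C@H](c2ccc(O[Si](C)(C)C(C)(C)C)cc2)O3)cc1 | intermediate
16 | 1-[2-bromo-6-hydroxy-4-(TBSO)phenyl]-2-[4-(TBSO)phenyl]-1-(unit BC)ethan-1-ol, both carbinol epimers | CC(C)(C)[Si](C)(C)Oc1ccc([C@H]2Oc3cc(O[Si](C)(C)C(C)(C)C)cc(C(O)(Cc4ccc(O[Si](C)(C)C(C)(C)C)cc4)c4c(O)cc(O[Si](C)(C)C(C)(C)C)cc4Br)c3[C@@H]2c2cc(O[Si](C)(C)C(C)(C)C)cc3c2[C@@H](c2cc(O[Si](C)(C)C(C)(C)C)cc(O[Si](C)(C)C(C)(C)C)c2)[C@H](c2ccc(O[Si](C)(C)C(C)(C)C)cc2)O3)cc1 | intermediate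
17 | 3-bromo-5-(TBSO)-2-{2-[4-(TBSO)phenyl]-1-(unit BC)ethenyl}phenol, E/Z mixture (not isolated) | CC(C)(C)[Si](C)(C)Oc1ccc([C@H]2Oc3cc(O[Si](C)(C)C(C)(C)C)cc(C(=Cc4ccc(O[Si](C)(C)C(C)(C)C)cc4)c4c(O)cc(O[Si](C)(C)C(C)(C)C)cc4Br)c3[C@@H]2c2cc(O[Si](C)(C)C(C)(C)C)cc3c2[C@@H](c2cc(O[Si](C)(C)C(C)(C)C)cc(O[Si](C)(C)C(C)(C)C)c2)[C@H](c2ccc(O[Si](C)(C)C(C)(C)C)cc2)O3)cc1 | intermediate
18 | (2R,3R)-4-bromo-6-(TBSO)-2-[4-(TBSO)phenyl]-3-(unit BC)-2,3-dihydro-1-benzofuran | CC(C)(C)[Si](C)(C)Oc1ccc([C@H]2Oc3cc(O[Si](C)(C)C(C)(C)C)cc([C@@H]4c5c(Br)cc(O[Si](C)(C)C(C)(C)C)cc5O[C@H]4c4ccc(O[Si](C)(C)C(C)(C)C)cc4)c3[C@@H]2c2cc(O[Si](C)(C)C(C)(C)C)cc3c2[C@@H](c2cc(O[Si](C)(C)C(C)(C)C)cc(O[Si](C)(C)C(C)(C)C)c2)[C@H](c2ccc(O[Si](C)(C)C(C)(C)C)cc2)O3)cc1 | intermediate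
19 | 3,4-dihydroxybenzaldehyde | O=Cc1ccc(O)c(O)c1 | starting material
20 | 3,4-bis(TBSO)benzaldehyde | O=Cc1ccc(O[Si](C)(C)C(C)(C)C)c(O[Si](C)(C)C(C)(C)C)c1 | intermediate
21 | 4-ethenyl-1,2-bis(TBSO)benzene | C=Cc1ccc(O[Si](C)(C)C(C)(C)C)c(O[Si](C)(C)C(C)(C)C)c1 | intermediate
22 | deca-TBS ether of the target: (2R,3R)-4-{(E)-2-[3,4-bis(TBSO)phenyl]ethenyl}-6-(TBSO)-2-[4-(TBSO)phenyl]-3-(unit BC)-2,3-dihydro-1-benzofuran | CC(C)(C)[Si](C)(C)Oc1ccc([C@H]2Oc3cc(O[Si](C)(C)C(C)(C)C)cc([C@@H]4c5c(/C=C/c6ccc(O[Si](C)(C)C(C)(C)C)c(O[Si](C)(C)C(C)(C)C)c6)cc(O[Si](C)(C)C(C)(C)C)cc5O[C@H]4c4ccc(O[Si](C)(C)C(C)(C)C)cc4)c3[C@@H]2c2cc(O[Si](C)(C)C(C)(C)C)cc3c2[C@@H](c2cc(O[Si](C)(C)C(C)(C)C)cc(O[Si](C)(C)C(C)(C)C)c2)[C@H](c2ccc(O[Si](C)(C)C(C)(C)C)cc2)O3)cc1 | intermediate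
23 | CNP0099535.1, ring A (2R,3R), ring B (2S,3S), ring C (2R,3R), E-stilbene | Oc1ccc([C@H]2Oc3cc(O)cc([C@@H]4c5c(/C=C/c6ccc(O)c(O)c6)cc(O)cc5O[C@H]4c4ccc(O)cc4)c3[C@@H]2c2cc(O)cc3c2[C@@H](c2cc(O)cc(O)c2)[C@H](c2ccc(O)cc2)O3)cc1 | target

## Step count and risks

Total steps: 14. Longest linear sequence: 11 (steps 1, 2, 3, 5, 6, 7, 8, 9, 10, 13, 14).

**Risk 1 — step 6 (the same transformation recurs in steps 8 and 10), the proposed new ring closure.**
- The acid may rest at the more stable diaryl cation / o-quinone methide instead of protonating the diaryl carbon.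
- In steps 8 and 10 the 4-silyloxybenzyl cation can instead be trapped by a neighbouring electron-rich ring in a seven-membered Friedel–Crafts closure.
- Reversible ring opening can erode the selectivity.
- One of the catalyst/substrate pairings may be mismatched.

Fallback (known chemistry, absolute control given up and replaced by separation): it sets out from 8 and comes back at 10. The ring is closed with an achiral Brønsted acid (diphenyl phosphate (PhO)2P(O)OH or CF3CO2H, CH2Cl2, 0 °C), the classical acid-catalysed phenol–alkene hydroalkoxylation. This gives the trans ring as the racemate, that is 10 together with its mirror image (2S,3S)-4-bromo-3-[3,5-bis(TBSO)phenyl]-6-(TBSO)-2-[4-(TBSO)phenyl]-2,3-dihydro-1-benzofuran F1; the two are separated by preparative supercritical-fluid chromatography on a chiral stationary phase and the route is rejoined at 10. In the later cycles the same achiral closure of 12 gives 14 together with its ring B diastereomer (2R,3R)-4-bromo-6-(TBSO)-2-[4-(TBSO)phenyl]-3-(unit C)-2,3-dihydro-1-benzofuran F2, and the closure of 16 gives 18 together with its ring A diastereomer (2S,3S)-4-bromo-6-(TBSO)-2-[4-(TBSO)phenyl]-3-(unit BC)-2,3-dihydro-1-benzofuran F3. Each of these pairs is a pair of diastereomers and is separated on silica, rejoining the route at 14 and at 18.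

**Risk 2 — step 7 (and step 9), addition of a hindered aryllithium to the hindered, enolisable ketone of 5.**
Enolisation or no reaction is likely.

Fallback (the crowded carbon is built from a non-enolisable diaryl ketone and a small benzyl nucleophile): it sets out from 10 (and 1) and comes back at 12. Vilsmeier–Haack formylation of 1 (POCl3, DMF, MeCN) gives 2-bromo-4,6-dihydroxybenzaldehyde F4, and TBSCl/imidazole silylates only the non-chelated OH to give 2-bromo-6-hydroxy-4-(TBSO)benzaldehyde F5. NaH (1.0 equiv) in THF converts F5 into sodium 3-bromo-2-formyl-5-(TBSO)phenolate F6. Aryllithium 11 (from 10, n-BuLi, −78 °C) adds to F6 to give, after aq. NH4Cl, the diaryl carbinol [2-bromo-6-hydroxy-4-(TBSO)phenyl](unit C)methanol F7, which MnO2 in CH2Cl2 oxidises to the 2-hydroxybenzophenone [2-bromo-6-hydroxy-4-(TBSO)phenyl](unit C)methanone F8. In parallel, p-cresol is silylated (TBSCl, imidazole) to tert-butyldimethyl(4-methylphenoxy)silane F9, brominated (NBS, AIBN, PhCF3, 80 °C) to [4-(bromomethyl)phenoxy](tert-butyl)dimethylsilane F10 and converted with Mg in Et2O into [4-(TBSO)benzyl]magnesium bromide F11. Excess F11 adds to F8 (THF, 0 °C; aq. NH4Cl) to give 12. For step 9 the same detour sets out from 14 and comes back at 16: aryllithium 15 adds to F6 to give [2-bromo-6-hydroxy-4-(TBSO)phenyl](unit BC)methanol F12, MnO2 oxidises it to [2-bromo-6-hydroxy-4-(TBSO)phenyl](unit BC)methanone F13, and F11 adds to F13 to give 16.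

**Risk 3 — step 13, Heck coupling on the hindered, electron-rich aryl bromide 18.**
Possible problems are slow oxidative addition, protodebromination and styrene oligomerisation.

Fallback (pre-formed alkenyl nucleophile instead of alkene insertion): it sets out from 21 and 18 and comes back at 22. Cross-metathesis of 21 with vinylboronic acid pinacol ester (second-generation Grubbs catalyst RuCl2(=CHPh)(H2IMes)(PCy3), CH2Cl2, 40 °C) gives 2-{(E)-2-[3,4-bis(TBSO)phenyl]ethenyl}-4,4,5,5-tetramethyl-1,3,2-dioxaborolane F14. Suzuki–Miyaura coupling of F14 with 18 (Pd(OAc)2, SPhos, K3PO4, toluene/H2O, 80 °C) gives 22 with retention of the E geometry.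

Further compounds

F1 | step 6 | (2S,3S)-4-bromo-3-[3,5-bis(TBSO)phenyl]-6-(TBSO)-2-[4-(TBSO)phenyl]-2,3-dihydro-1-benzofuran (enantiomer of 10) | Brc1cc(O[Si](C)(C)C(C)(C)C)cc2c1[C@H](c1cc(O[Si](C)(C)C(C)(C)C)cc(O[Si](C)(C)C(C)(C)C)c1)[C@@H](c1ccc(O[Si](C)(C)C(C)(C)C)cc1)O2
F2 | step 6 | (2R,3R)-4-bromo-6-(TBSO)-2-[4-(TBSO)phenyl]-3-(unit C)-2,3-dihydro-1-benzofuran (ring B diastereomer of 14) | CC(C)(C)[Si](C)(C)Oc1ccc([C@@H]2Oc3cc(O[Si](C)(C)C(C)(C)C)cc(Br)c3[C@H]2c2cc(O[Si](C)(C)C(C)(C)C)cc3c2[C@@H](c2cc(O[Si](C)(C)C(C)(C)C)cc(O[Si](C)(C)C(C)(C)C)c2)[C@H](c2ccc(O[Si](C)(C)C(C)(C)C)cc2)O3)cc1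
F3 | step 6 | (2S,3S)-4-bromo-6-(TBSO)-2-[4-(TBSO)phenyl]-3-(unit BC)-2,3-dihydro-1-benzofuran (ring A diastereomer of 18) | CC(C)(C)[Si](C)(C)Oc1ccc([C@H]2Oc3cc(O[Si](C)(C)C(C)(C)C)cc([C@H]4c5c(Br)cc(O[Si](C)(C)C(C)(C)C)cc5O[C@@H]4c4ccc(O[Si](C)(C)C(C)(C)C)cc4)c3[C@@H]2c2cc(O[Si](C)(C)C(C)(C)C)cc3c2[C@@H](c2cc(O[Si](C)(C)C(C)(C)C)cc(O[Si](C)(C)C(C)(C)C)c2)[C@H](c2ccc(O[Si](C)(C)C(C)(C)C)cc2)O3)cc1
F4 | step 7 | 2-bromo-4,6-dihydroxybenzaldehyde | O=Cc1c(O)cc(O)cc1Br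
F5 | step 7 | 2-bromo-6-hydroxy-4-(TBSO)benzaldehyde | O=Cc1c(O)cc(O[Si](C)(C)C(C)(C)C)cc1Br
F6 | step 7 | sodium 3-bromo-2-formyl-5-(TBSO)phenolate | [Na+].[O-]c1cc(O[Si](C)(C)C(C)(C)C)cc(Br)c1C=O
F7 | step 7 | [2-bromo-6-hydroxy-4-(TBSO)phenyl](unit C)methanol, both carbinol epimers | OC(c1c(O)cc(O[Si](C)(C)C(C)(C)C)cc1Br)c1cc(O[Si](C)(C)C(C)(C)C)cc2c1[C@@H](c1cc(O[Si](C)(C)C(C)(C)C)cc(O[Si](C)(C)C(C)(C)C)c1)[C@H](c1ccc(O[Si](C)(C)C(C)(C)C)cc1)O2
F8 | step 7 | [2-bromo-6-hydroxy-4-(TBSO)phenyl](unit C)methanone | O=C(c1c(O)cc(O[Si](C)(C)C(C)(C)C)cc1Br)c1cc(O[Si](C)(C)C(C)(C)C)cc2c1[C@@H](c1cc(O[Si](C)(C)C(C)(C)C)cc(O[Si](C)(C)C(C)(C)C)c1)[C@H](c1ccc(O[Si](C)(C)C(C)(C)C)cc1)O2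
F9 | step 7 | tert-butyldimethyl(4-methylphenoxy)silane | Cc1ccc(O[Si](C)(C)C(C)(C)C)cc1
F10 | step 7 | [4-(bromomethyl)phenoxy](tert-butyl)dimethylsilane | BrCc1ccc(O[Si](C)(C)C(C)(C)C)cc1
F11 | step 7 | [4-(TBSO)benzyl]magnesium bromide | Br[Mg]Cc1ccc(O[Si](C)(C)C(C)(C)C)cc1
F12 | step 7 | [2-bromo-6-hydroxy-4-(TBSO)phenyl](unit BC)methanol, both carbinol epimers | CC(C)(C)[Si](C)(C)Oc1ccc([C@H]2Oc3cc(O[Si](C)(C)C(C)(C)C)cc(C(O)c4c(O)cc(O[Si](C)(C)C(C)(C)C)cc4Br)c3[C@@H]2c2cc(O[Si](C)(C)C(C)(C)C)cc3c2[C@@H](c2cc(O[Si](C)(C)C(C)(C)C)cc(O[Si](C)(C)C(C)(C)C)c2)[C@H](c2ccc(O[Si](C)(C)C(C)(C)C)cc2)O3)cc1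
F13 | step 7 | [2-bromo-6-hydroxy-4-(TBSO)phenyl](unit BC)methanone | CC(C)(C)[Si](C)(C)Oc1ccc([C@H]2Oc3cc(O[Si](C)(C)C(C)(C)C)cc(C(=O)c4c(O)cc(O[Si](C)(C)C(C)(C)C)cc4Br)c3[C@@H]2c2cc(O[Si](C)(C)C(C)(C)C)cc3c2[C@@H](c2cc(O[Si](C)(C)C(C)(C)C)cc(O[Si](C)(C)C(C)(C)C)c2)[C@H](c2ccc(O[Si](C)(C)C(C)(C)C)cc2)O3)cc1
F14 | step 13 | 2-{(E)-2-[3,4-bis(TBSO)phenyl]ethenyl}-4,4,5,5-tetramethyl-1,3,2-dioxaborolane | CC1(C)OB(/C=C/c2ccc(O[Si](C)(C)C(C)(C)C)c(O[Si](C)(C)C(C)(C)C)c2)OC1(C)C
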